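I balanced the catalyst first.

| flask | substrate | gas phase | protic impurity | free catalyst | stray impurity | remark | time |
|---|---|---|---|---|---|---|---|
| violet | 0.29 M | 16 mM (held) | 0.0145 M | 0.43 mM | 0.39 mM | run made earlier |  |
| green | 0.29 M | 16 mM (held) | 0.0145 M | 0.96 mM | 0.39 mM | run made earlier |  |
| flask | 0.29 M | 16 mM (held) | 0.0145 M | 0.64 mM | 0.39 mM |  | 25 min |

| run | time / min | target / % |
|---|---|---|
| violet | 2.00 | 2.4 |
| violet | 6.00 | 6.2 |
| violet | 12.0 | 11.3 |
| violet | 20.0 | 17.4 |
| violet | 25.0 | 21.3 |
| green | 2.00 | 9.6 |
| green | 4.00 | 19.8 |
| green | 8.00 | 38.1 |
| green | 12.0 | 54.6 |
| green | 25.0 | 88.1 |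

(standard deviation of a reading: 0.3 percentage points)

- at the start none of the gas phase is in solution

- east: doubling the saturation concentration of gas phase, all else as stated
- north-east: doubling the amount of free catalyst, all else as stated
- north-west: doubling the transfer coefficient of the gas phase, all else as stated

- amount of target at 25 min, in percent of the substrate charged
- the change that raises the amount of target at 25 min, in percent of the substrate charged most ("none" if none brings more than 2 percentage points) (east / north-east / north-west / none)
- amount of target at 25 min, in percent of the substrate charged, after east

- I read each run as one rate constant: the logarithm of charged substrate over substrate left at the last reading, divided by its time. That gave 0.00958 min⁻¹ for violet and 0.0851 min⁻¹ for green.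
- Catalyst rose 2.23-fold from violet to green, but the constant rose 8.88-fold. So I supposed that each stray impurity kills one catalyst for good.
- In the flask I got 0.250 mM of working catalyst, the charged free catalyst minus the charged stray impurity. In the flask the stray impurity was the limiting reagent of that poisoning.
- I turned the question round. On my supposition a dead flask needed a catalyst charge at or below 0.39 mM. The flask stood 0.250 mM above that line, violet 0.0400 mM and green 0.570 mM.
- Scaling by working catalyst gave 0.0373 min⁻¹ from green and 0.0599 min⁻¹ from violet. I took their mean, which gave 70.3% target.
- Doubling the catalyst multiplied working catalyst by 3.56, so I chose north-east. No run varied the gas. If the rate is first order in it, east gives 91.2%.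
- The forecast said 54%, north-east, and 78% after east, on “the stray impurity titrating catalyst”. My target figure was higher.
- The flask gave 66.2%, and 91.4% after east. The best change was north-east, gaining 29 percentage points against 25 points for east.

    free catalyst + stray impurity → spent catalyst (k = 15000 M⁻¹ min⁻¹)
    gas phase ⇌ dissolved gas, rate k2*(csat - [dissolved gas]) (kL = 1.60 min⁻¹)
    substrate + dissolved gas + free catalyst → free catalyst + target (k = 16000 M⁻² min⁻¹)
    dissolved gas + protic impurity → quenched reagent (k = 0.850 M⁻¹ min⁻¹)

- In the flask, against 0.250 mM of working catalyst, the stray impurity had a lifetime of 0.267 min, far shorter than the 25 min of the run. In the flask, free catalyst read 39.1% at 2.50 min and 39.1% at 25.0 min, matching the working share of 39.1%, with spent catalyst at 60.9% and 0% stray impurity left. The neighbour flask charged with 0.49 M of substrate had the same working catalyst, held 39.1% free catalyst and gave 57.8% target.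

All runs come from a simulation on assumed constants, noise included.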